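The route disconnects the O1–C5 bond of the oxolane ring (ring labels: O1, C2 aryl, C3 CH2OH, C4 aroyl, C5 CH2) and reads the array aroyl C=O–C4–C5–O1 as a β-alkoxy ketone, the retron of a homoenolate. C4, C5 and the future carbonyl carbon are therefore folded into a 1-arylcyclopropanol. In one operation, copper-catalysed oxidative ring opening releases the strain, unveils the aryl ketone and forges O1–C5 from the C2 hydroxyl. Both cyclopropane stereocentres are erased or made epimerisable, so every cyclopropanol diastereomer converges on the 3,4-trans product. The precursor is a syn-(1R,2R) 1,3-diol monosilyl ether whose central carbon carries a 2-hydroxy-2-(3,4,5-trimethoxyphenyl)cyclopropyl group, assembled by a Kulinkovich coupling.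

Key step: step 5

Remark: in the ring labels above the target is (2R,3R,4S), that is 2,3-cis and 3,4-trans. Systematic names number the oxolane in the opposite direction. C1' denotes the carbinol carbon of the cyclopropanol, which becomes the carbonyl carbon.

Step 1
Reactants: 1 buta-1,3-diene; 2 bis(pinacolato)diboron
Product: 3 (Z)-1,4-bis(4,4,5,5-tetramethyl-1,3,2-dioxaborolan-2-yl)but-2-ene
Conditions: Pt(PPh3)4 (3 mol %), toluene, 80 °C, sealed vessel
Reagents that add atoms: none
Why: Oxidative addition of the B–B bond to zerovalent platinum, insertion of the s-cis diene and reductive elimination from the π-allyl(boryl)platinum intermediate should give the 1,4-adduct with Z geometry (platinum-catalysed 1,4-diboration of a 1,3-diene).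

Step 2
Reactants: 3 (Z)-1,4-bis(4,4,5,5-tetramethyl-1,3,2-dioxaborolan-2-yl)but-2-ene; 4 3,4-dimethoxybenzaldehyde
Product: 6 (1R,2R)-1-(3,4-dimethoxyphenyl)-2-ethenylpropane-1,3-diol, via O-boryl homoallyl boronate 5 (not isolated)
Conditions: (R)-TRIP [(R)-3,3'-bis(2,4,6-triisopropylphenyl)-1,1'-binaphthyl-2,2'-diyl hydrogen phosphate] (5 mol %), toluene, −30 °C; then NaOH, H2O2, THF/H2O, 0 °C
Reagents that add atoms: hydrogen peroxide, OO
Why: Chiral phosphoric acid-catalysed allylboration through a closed chair transition state, in which the Z geometry of 3 places the CH2Bpin group axial and so gives the syn relationship of the C2 oxygen and the C3 CH2 group, the (R)-catalyst is expected to direct addition to the Re face of the aryl aldehyde (as with allyl- and Z-crotylboronic pinacol esters) to set the (1R) carbinol, and oxidative work-up turns the remaining primary C–B bond into the hydroxymethyl group.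

Step 3
Reactants: 6 (1R,2R)-1-(3,4-dimethoxyphenyl)-2-ethenylpropane-1,3-diol
Product: 7 (1R,2R)-2-({[tert-butyl(dimethyl)silyl]oxy}methyl)-1-(3,4-dimethoxyphenyl)but-3-en-1-ol
Conditions: TBSCl (1.05 equiv), imidazole, CH2Cl2, −20 → 0 °C
Reagents that add atoms: TBSCl, CC(C)(C)[Si](C)(C)Cl
Why: Silyl ether formation is much faster at the unhindered primary hydroxyl than at the secondary benzylic one, which leaves the C2 hydroxyl free as directing group for step 4 and as nucleophile for step 5.

Step 4
Reactants: 7 (1R,2R)-2-({[tert-butyl(dimethyl)silyl]oxy}methyl)-1-(3,4-dimethoxyphenyl)but-3-en-1-ol; 8 methyl 3,4,5-trimethoxybenzoate (1.5 equiv)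
Product: 9 (1R,2R)-3-{[tert-butyl(dimethyl)silyl]oxy}-1-(3,4-dimethoxyphenyl)-2-[2-hydroxy-2-(3,4,5-trimethoxyphenyl)cyclopropyl]propan-1-ol (mixture of diastereomers at the two cyclopropane carbons)
Conditions: Ti(OiPr)4 (1.0 equiv), c-C6H11MgCl (4.5 equiv, slow addition), THF, rt
Reagents that add atoms: none
Why: Kulinkovich cyclopropanation with alkene exchange, in which the titanacyclopropane formed from the cyclohexyl Grignard reagent exchanges cyclohexene for the terminal alkene of 7 (assisted by the homoallylic titanium alkoxide) and adds twice to the ester carbonyl; the configuration of the two new cyclopropane centres is immaterial because step 5 destroys one and equilibrates the other.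

Step 5
Reactants: 9 (1R,2R)-3-{[tert-butyl(dimethyl)silyl]oxy}-1-(3,4-dimethoxyphenyl)-2-[2-hydroxy-2-(3,4,5-trimethoxyphenyl)cyclopropyl]propan-1-ol
Product: 11 [(3S,4R,5R)-4-({[tert-butyl(dimethyl)silyl]oxy}methyl)-5-(3,4-dimethoxyphenyl)oxolan-3-yl](3,4,5-trimethoxyphenyl)methanone, via C4-epimeric oxolane ketone mixture 10 (not isolated)
Conditions: Cu(OTf)2 (20 mol %), 2,2'-bipyridine (20 mol %), O2 (1 atm), MeCN, rt → 40 °C; silica plug; then DBU (0.2 equiv), CH2Cl2, rt
Reagents that add atoms: none
Why: Ligand exchange gives a divalent copper cyclopropoxide that undergoes strain-driven scission of the less substituted C1'–C5 bond, unveiling the aryl ketone and leaving a C5 radical or organocopper next to the copper-bound C2 alkoxide; collapse to a six-membered alkyl(alkoxo) trivalent copper chelate and C–O reductive elimination forms O1–C5, monovalent copper is reoxidised by O2, and DBU then equilibrates C4 through the enol. The closest known reaction type is the copper-catalysed ring-opening functionalisation of cyclopropanols (β-keto radical or homoenolate chemistry), in its intramolecular C–O variant with hydroxy-substituted cyclopropanols. The oxolane closes in a formally 5-exo-tet sense at primary C5, and an alternative β-hydride elimination followed by 5-endo-trig oxa-Michael addition would converge on the same product. No stereocentre is created in the bond-forming event: C2 and C3 are carried over from 7, C1' becomes sp2, and C4 is set under thermodynamic control with the aroyl group trans to the C3 CH2OTBS group, avoiding the all-cis arrangement. The step needs cleavage of C1'–C5 rather than C1'–C4; this is secured because ring opening is reversible and only capture at C5 closes an unstrained five-membered ring (capture at C4 would need an oxetane), while the competing primary hydroxyl is masked as its silyl ether.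

Step 6
Reactants: 11 [(3S,4R,5R)-4-({[tert-butyl(dimethyl)silyl]oxy}methyl)-5-(3,4-dimethoxyphenyl)oxolan-3-yl](3,4,5-trimethoxyphenyl)methanone
Product: 12 [(3S,4R,5R)-5-(3,4-dimethoxyphenyl)-4-(hydroxymethyl)oxolan-3-yl](3,4,5-trimethoxyphenyl)methanone (CNP0271206.1)
Conditions: HF·pyridine, pyridine, THF, 0 °C → rt
Reagents that add atoms: none
Why: Fluoride-mediated cleavage of the primary silyl ether under buffered, non-basic and only weakly acidic conditions, chosen so that neither C4 (enolisation) nor the electron-rich benzylic C2–O bond (ionisation) is disturbed.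

Compound list
1 | buta-1,3-diene | C=CC=C | starting material
2 | bis(pinacolato)diboron | CC1(C)OB(OC1(C)C)B1OC(C)(C)C(C)(C)O1 | starting material
3 | (Z)-1,4-bis(4,4,5,5-tetramethyl-1,3,2-dioxaborolan-2-yl)but-2-ene | CC1(C)OB(C/C=C\CB2OC(C)(C)C(C)(C)O2)OC1(C)C | intermediate
4 | 3,4-dimethoxybenzaldehyde | COc1ccc(C=O)cc1OC | starting material
5 | 2-{[(1R,2S)-1-(3,4-dimethoxyphenyl)-2-[(4,4,5,5-tetramethyl-1,3,2-dioxaborolan-2-yl)methyl]but-3-en-1-yl]oxy}-4,4,5,5-tetramethyl-1,3,2-dioxaborolane | COc1ccc([C@H](OB2OC(C)(C)C(C)(C)O2)[C@@H](CB2OC(C)(C)C(C)(C)O2)C=C)cc1OC | intermediate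
6 | (1R,2R)-1-(3,4-dimethoxyphenyl)-2-ethenylpropane-1,3-diol | COc1ccc([C@H](O)[C@@H](CO)C=C)cc1OC | intermediate
7 | (1R,2R)-2-({[tert-butyl(dimethyl)silyl]oxy}methyl)-1-(3,4-dimethoxyphenyl)but-3-en-1-ol | COc1ccc([C@H](O)[C@@H](CO[Si](C)(C)C(C)(C)C)C=C)cc1OC | intermediate
8 | methyl 3,4,5-trimethoxybenzoate | COC(=O)c1cc(OC)c(OC)c(OC)c1 | starting material
9 | (1R,2R)-3-{[tert-butyl(dimethyl)silyl]oxy}-1-(3,4-dimethoxyphenyl)-2-[2-hydroxy-2-(3,4,5-trimethoxyphenyl)cyclopropyl]propan-1-ol, cyclopropane centres undefined | COc1ccc([C@H](O)[C@@H](CO[Si](C)(C)C(C)(C)C)C2CC2(O)c3cc(OC)c(OC)c(OC)c3)cc1OC | intermediate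
10 | [(4R,5R)-4-({[tert-butyl(dimethyl)silyl]oxy}methyl)-5-(3,4-dimethoxyphenyl)oxolan-3-yl](3,4,5-trimethoxyphenyl)methanone, mixture of epimers at the aroyl-bearing carbon | COc1ccc([C@@H]2OCC(C(=O)c3cc(OC)c(OC)c(OC)c3)[C@@H]2CO[Si](C)(C)C(C)(C)C)cc1OC | intermediate
11 | [(3S,4R,5R)-4-({[tert-butyl(dimethyl)silyl]oxy}methyl)-5-(3,4-dimethoxyphenyl)oxolan-3-yl](3,4,5-trimethoxyphenyl)methanone | COc1ccc([C@@H]2OC[C@@H](C(=O)c3cc(OC)c(OC)c(OC)c3)[C@@H]2CO[Si](C)(C)C(C)(C)C)cc1OC | intermediate
12 | [(3S,4R,5R)-5-(3,4-dimethoxyphenyl)-4-(hydroxymethyl)oxolan-3-yl](3,4,5-trimethoxyphenyl)methanone | COc1ccc([C@@H]2OC[C@@H](C(=O)c3cc(OC)c(OC)c(OC)c3)[C@@H]2CO)cc1OC | target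

Total step count: 6. Longest linear sequence: 6 steps (1 → 3 → 6 → 7 → 9 → 11 → 12).

Steps most likely to fail

Step 5. The ring opening may take the wrong course, by cleavage of the more substituted C1'–C4 bond, by interception of the C5 radical by O2 before the C–O bond forms, or by loss of the silyl ether to the Lewis-acidic copper salt, which would free the competing primary hydroxyl. The fallback sets out from 9 and comes back at 11; it makes the ring opening polar and separates it from the C–O bond formation. Treating 9 with Pd(OAc)2 (10 mol %) and pyridine under O2 in toluene at rt to 40 °C should give the α-methylene ketone (3R,4R)-3-({[tert-butyl(dimethyl)silyl]oxy}methyl)-4-(3,4-dimethoxyphenyl)-4-hydroxy-2-methylidene-1-(3,4,5-trimethoxyphenyl)butan-1-one F1. This would arise by β-carbon elimination of the less hindered C1'–C5 bond from the divalent palladium cyclopropoxide, followed by β-hydride elimination. Catalytic KOtBu in THF/t-BuOH should then close O1–C5 by 5-endo-trig oxa-Michael addition of the C2 alkoxide and equilibrate C4, giving 11.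

Step 4. Ligand exchange of the α-branched alkene onto the titanacyclopropane may be slow, so that the electron-rich aryl ester is consumed by direct Grignard addition or simply recovered. The fallback sets out from 7 and comes back at 9; a temporary ester tether makes the alkene–ester coupling intramolecular. Acylation of 7 with 3,4,5-trimethoxybenzoyl chloride (Et3N, DMAP, CH2Cl2) should give the homoallylic ester (1R,2R)-2-({[tert-butyl(dimethyl)silyl]oxy}methyl)-1-(3,4-dimethoxyphenyl)but-3-en-1-yl 3,4,5-trimethoxybenzoate F2. Ti(OiPr)4 and i-PrMgCl (2.2 equiv) in Et2O, −78 °C → rt, then generate a divalent titanium–alkene complex on the tethered vinyl group. This attacks its own ester carbonyl (intramolecular nucleophilic acyl substitution) and then the released ketone, giving 9 with the C2 hydroxyl set free on work-up.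

Step 2. Enantiofacial discrimination may be insufficient with the bulky γ-(borylmethyl) reagent, an uncatalysed background reaction may compete, or the induction may run in the opposite sense. The fallback sets out from 4 and comes back at 7, so that steps 1 and 3 are not needed; auxiliary control replaces catalyst control.
- (R)-4-Benzyl-1,3-oxazolidin-2-one is N-acylated with 3-{[tert-butyl(dimethyl)silyl]oxy}propanoic acid (pivaloyl chloride, Et3N, LiCl, THF) to give the imide (R)-4-benzyl-3-(3-{[tert-butyl(dimethyl)silyl]oxy}propanoyl)-1,3-oxazolidin-2-one F3.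
- Its Z-boron enolate (Bu2BOTf, i-Pr2NEt, CH2Cl2, −78 °C) should add to 4 in an Evans syn aldol reaction to give (R)-4-benzyl-3-[(2R,3R)-2-({[tert-butyl(dimethyl)silyl]oxy}methyl)-3-(3,4-dimethoxyphenyl)-3-hydroxypropanoyl]-1,3-oxazolidin-2-one F4.
- TESOTf and 2,6-lutidine give the triethylsilyl ether (R)-4-benzyl-3-[(2R,3R)-2-({[tert-butyl(dimethyl)silyl]oxy}methyl)-3-(3,4-dimethoxyphenyl)-3-[(triethylsilyl)oxy]propanoyl]-1,3-oxazolidin-2-one F5.
- LiBH4 (THF/MeOH) removes the auxiliary to give (2R,3R)-2-({[tert-butyl(dimethyl)silyl]oxy}methyl)-3-(3,4-dimethoxyphenyl)-3-[(triethylsilyl)oxy]propan-1-ol F6.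
- Dess–Martin oxidation gives (2R,3R)-2-({[tert-butyl(dimethyl)silyl]oxy}methyl)-3-(3,4-dimethoxyphenyl)-3-[(triethylsilyl)oxy]propanal F7.
- Wittig methylenation (Ph3P=CH2, THF, −78 → 0 °C) gives tert-butyl({(2R,3R)-3-(3,4-dimethoxyphenyl)-2-ethenyl-3-[(triethylsilyl)oxy]propyl}oxy)dimethylsilane F8.
- Selective removal of the secondary triethylsilyl ether (AcOH/THF/H2O, rt) returns 7.

Further compounds
F1 | step 5 | (3R,4R)-3-({[tert-butyl(dimethyl)silyl]oxy}methyl)-4-(3,4-dimethoxyphenyl)-4-hydroxy-2-methylidene-1-(3,4,5-trimethoxyphenyl)butan-1-one | COc1ccc([C@H](O)[C@@H](CO[Si](C)(C)C(C)(C)C)C(=C)C(=O)c2cc(OC)c(OC)c(OC)c2)cc1OC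
F2 | step 4 | (1R,2R)-2-({[tert-butyl(dimethyl)silyl]oxy}methyl)-1-(3,4-dimethoxyphenyl)but-3-en-1-yl 3,4,5-trimethoxybenzoate | COc1ccc([C@H](OC(=O)c2cc(OC)c(OC)c(OC)c2)[C@@H](CO[Si](C)(C)C(C)(C)C)C=C)cc1OC
F3 | step 2 | (R)-4-benzyl-3-(3-{[tert-butyl(dimethyl)silyl]oxy}propanoyl)-1,3-oxazolidin-2-one | O=C(CCO[Si](C)(C)C(C)(C)C)N1[C@H](Cc2ccccc2)COC1=O
F4 | step 2 | (R)-4-benzyl-3-[(2R,3R)-2-({[tert-butyl(dimethyl)silyl]oxy}methyl)-3-(3,4-dimethoxyphenyl)-3-hydroxypropanoyl]-1,3-oxazolidin-2-one | COc1ccc([C@H](O)[C@@H](CO[Si](C)(C)C(C)(C)C)C(=O)N2[C@H](Cc3ccccc3)COC2=O)cc1OC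
F5 | step 2 | (R)-4-benzyl-3-[(2R,3R)-2-({[tert-butyl(dimethyl)silyl]oxy}methyl)-3-(3,4-dimethoxyphenyl)-3-[(triethylsilyl)oxy]propanoyl]-1,3-oxazolidin-2-one | COc1ccc([C@H](O[Si](CC)(CC)CC)[C@@H](CO[Si](C)(C)C(C)(C)C)C(=O)N2[C@H](Cc3ccccc3)COC2=O)cc1OC
F6 | step 2 | (2R,3R)-2-({[tert-butyl(dimethyl)silyl]oxy}methyl)-3-(3,4-dimethoxyphenyl)-3-[(triethylsilyl)oxy]propan-1-ol | COc1ccc([C@H](O[Si](CC)(CC)CC)[C@@H](CO[Si](C)(C)C(C)(C)C)CO)cc1OC
F7 | step 2 | (2R,3R)-2-({[tert-butyl(dimethyl)silyl]oxy}methyl)-3-(3,4-dimethoxyphenyl)-3-[(triethylsilyl)oxy]propanal | COc1ccc([C@H](O[Si](CC)(CC)CC)[C@@H](CO[Si](C)(C)C(C)(C)C)C=O)cc1OC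
F8 | step 2 | tert-butyl({(2R,3R)-3-(3,4-dimethoxyphenyl)-2-ethenyl-3-[(triethylsilyl)oxy]propyl}oxy)dimethylsilane | COc1ccc([C@H](O[Si](CC)(CC)CC)[C@@H](CO[Si](C)(C)C(C)(C)C)C=C)cc1OC
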